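**Retrosynthetic overview**

1. Target 17 comes from global hydrogenolysis of tri-O-benzyl flavanone 16. Ring C is cut at O1–C8a and C4–C4a, giving 3,5-bis(benzyloxy)benzyne (from 5) and the O1–C2–C3–C4(=O) unit of (S)-β-silyloxy ester 13.
2. Enabling feature: in ring A, O1 (on C8a) and the acyl carbon C4 (on C4a) sit on adjacent carbons and C4a is flanked by the C5 oxygen. The aryne C4a≡C8a therefore carries an alkoxy group next to one aryne carbon, which sends an O-nucleophile to C8a and the carbanion to C4a. In ring C, O1 and C4 are 1,3-related through C2 and C3, that is a β-hydroxy ester.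
3. C2 is set by Noyori hydrogenation of β-keto ester 11, made from aryl bromide 9 by carbonylative malonate coupling.
4. Ring order: ring D (the dimethylpyranone on ring B) is closed first by Kabbe condensation; ring A is bought as a phloroglucinol ether; ring C is closed last in the key step.

Key step: step 9

Assumption: 1 and 6 are taken as purchasable, and flavanone numbering (O1, C2, C3, C4, C4a, C5 to C8, C8a) is used for rings C and A.

**Route**

Step 1
Reactants: 1 3,5-bis(benzyloxy)phenol
Product: 2 3,5-bis(benzyloxy)-2-bromophenol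
Conditions: NBS (1.0 equiv), CH2Cl2, −78 °C to rt
Reagents that add atoms: N-bromosuccinimide, O=C1CCC(=O)N1Br
Why: Electrophilic aromatic bromination, in which the hydrogen-bonding phenol OH should deliver NBS at low temperature to the ortho carbon C2 in preference to C4 between the two ethers.

Step 2
Reactants: 2 3,5-bis(benzyloxy)-2-bromophenol
Product: 5 3,5-bis(benzyloxy)-2-(trimethylsilyl)phenyl trifluoromethanesulfonate, via aryl trimethylsilyl ether 3 (not isolated), via lithium 2-silylphenolate 4 (not isolated)
Conditions: HMDS, THF, 70 °C, then evaporation; n-BuLi, THF, −78 °C; Tf2O, −78 °C to rt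
Reagents that add atoms: hexamethyldisilazane, C[Si](C)(C)N[Si](C)(C)C; trifluoromethanesulfonic anhydride, O=S(=O)(OS(=O)(=O)C(F)(F)F)C(F)(F)F
Why: O-silylation, bromine–lithium exchange and retro-Brook (1,3 O-to-C) silyl migration should place the silyl group on C2, and triflation of the phenolate then gives the o-silylaryl triflate in the standard one-flask way.

Step 3
Reactants: 6 1-(2,3-dihydroxyphenyl)ethanone
Product: 7 1-(5-bromo-2,3-dihydroxyphenyl)ethanone
Conditions: Br2 (1.0 equiv), AcOH, rt
Reagents that add atoms: bromine, BrBr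
Why: Electrophilic aromatic bromination should occur at C5, which is para to the C2 hydroxyl and meta to the acetyl group, whereas the positions ortho and para to the C3 hydroxyl are deactivated by the acetyl group.

Step 4
Reactants: 7 1-(5-bromo-2,3-dihydroxyphenyl)ethanone
Product: 8 6-bromo-8-hydroxy-2,2-dimethylchroman-4-one
Conditions: acetone (5 equiv), pyrrolidine (1 equiv), MeOH, reflux, under argon
Reagents that add atoms: acetone, CC(C)=O
Why: Kabbe condensation, in which pyrrolidine-mediated aldol condensation of the methyl ketone with acetone and oxa-Michael addition of the ortho hydroxyl should close the 2,2-dimethylpyranone ring D and leave the other hydroxyl free.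

Step 5
Reactants: 8 6-bromo-8-hydroxy-2,2-dimethylchroman-4-one
Product: 9 8-(benzyloxy)-6-bromo-2,2-dimethylchroman-4-one
Conditions: BnBr, K2CO3, DMF, rt to 50 °C
Reagents that add atoms: benzyl bromide, BrCc1ccccc1
Why: Williamson ether synthesis on the only remaining phenol.

Step 6
Reactants: 9 8-(benzyloxy)-6-bromo-2,2-dimethylchroman-4-one
Product: 11 methyl 3-[8-(benzyloxy)-2,2-dimethyl-4-oxochroman-6-yl]-3-oxopropanoate, via acylmalonic half ester 10 (not isolated)
Conditions: Pd(dba)2 (5 mol %), Xantphos (5 mol %), CO (1 atm), potassium methyl malonate (2 equiv), MgCl2 (1.5 equiv), Et3N (2 equiv), dioxane, 80 °C; then 1 M HCl, rt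
Reagents that add atoms: carbon monoxide, [C-]#[O+]; potassium methyl malonate, COC(=O)CC(=O)[O-].[K+]
Why: Palladium-catalysed carbonylative coupling of an aryl bromide with a magnesium malonate half-ester enolate, followed by decarboxylation on acidification, is a known entry to aryl β-keto esters, and the malonate should be enolised far more readily than the ring D ketone.

Step 7
Reactants: 11 methyl 3-[8-(benzyloxy)-2,2-dimethyl-4-oxochroman-6-yl]-3-oxopropanoate
Product: 12 methyl (3S)-3-[8-(benzyloxy)-2,2-dimethyl-4-oxochroman-6-yl]-3-hydroxypropanoate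
Conditions: RuCl2[(R)-BINAP](dmf)n (1 mol %), H2 (50 atm), MeOH, 50 °C
Reagents that add atoms: none
Why: Noyori asymmetric hydrogenation, in which chelation of the β-keto ester to the (R)-BINAP ruthenium dichloride catalyst fixes the face of hydride delivery and should give the (S)-carbinol from an aryl β-keto ester, while the non-chelating ring D ketone and the benzyl ether should not be reduced.

Step 8
Reactants: 12 methyl (3S)-3-[8-(benzyloxy)-2,2-dimethyl-4-oxochroman-6-yl]-3-hydroxypropanoate
Product: 13 methyl (3S)-3-[8-(benzyloxy)-2,2-dimethyl-4-oxochroman-6-yl]-3-[(trimethylsilyl)oxy]propanoate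
Conditions: N-(trimethylsilyl)imidazole (1.2 equiv), CH2Cl2, rt; used after filtration through a short pad and evaporation
Reagents that add atoms: N-(trimethylsilyl)imidazole, C[Si](C)(C)n1ccnc1
Why: Silylation of a secondary alcohol with a neutral silyl-transfer reagent should give the labile silyl ether with imidazole as the only by-product and without touching the stereocenter.

Step 9
Reactants: 13 methyl (3S)-3-[8-(benzyloxy)-2,2-dimethyl-4-oxochroman-6-yl]-3-[(trimethylsilyl)oxy]propanoate; 5 3,5-bis(benzyloxy)-2-(trimethylsilyl)phenyl trifluoromethanesulfonate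
Product: 16 (2S)-5,7-bis(benzyloxy)-2-[8-(benzyloxy)-2,2-dimethyl-4-oxochroman-6-yl]chroman-4-one, via 3,5-bis(benzyloxy)benzyne 14 (not isolated), via aryl potassium adduct 15 (not isolated)
Conditions: 5 (2 equiv), KF (4 equiv), 18-crown-6 (4 equiv), THF, 0 °C to rt, 13 added slowly over several hours
Reagents that add atoms: none
Why: Proposed new method: fluoride converts 5 into aryne 14 and (directly, or through the methoxide released later) unmasks the silyl ether of 13 as an alkoxide, whose oxygen adds to the aryne carbon remote from the flanking benzyloxy group (the future C8a) to give aryl anion 15 with the charge on the future C4a; this anion attacks the methyl ester and expels methoxide, so that O1–C8a and C4–C4a form in one operation. The closest known reaction type is the fluoride-mediated annulation of arynes from o-silylaryl triflates with methyl salicylates to give xanthones (O-arylation followed by intramolecular acyl substitution), and what is new is an aliphatic, stereodefined β-silyloxy ester as the O/acyl partner. Ring C closes by 6-exo-trig addition of the aryl carbanion to the ester carbonyl followed by loss of methoxide. No stereocenter is formed: C2 comes from step 7 and should keep its S configuration because none of its bonds is broken. The step needs regioselectivity (oxygen at C8a, acyl at C4a), which the C5 benzyloxy group secures by polarising the aryne so that the nucleophile attacks the meta carbon and the anion forms next to oxygen, and it needs cyclisation to outrun protonation, which the proton-free silyl ether (methoxide is trapped as MeOSiMe3 by the next molecule of 13) and THF as solvent secure. Slow addition of 13 keeps the free alkoxide low, so that retro-aldol cleavage, enolisation of the ring D ketone and base-induced opening of ring C should be minimised.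

Step 10
Reactants: 16 (2S)-5,7-bis(benzyloxy)-2-[8-(benzyloxy)-2,2-dimethyl-4-oxochroman-6-yl]chroman-4-one
Product: 17 (2S)-5,7-dihydroxy-2-(8-hydroxy-2,2-dimethyl-4-oxochroman-6-yl)chroman-4-one (CNP0303522.1)
Conditions: H2 (1 atm), 10% Pd/C, EtOAc/THF, rt
Reagents that add atoms: none
Why: Catalytic hydrogenolysis of aryl benzyl ethers under neutral conditions should free the three phenols, while the cyclic C2–O1 benzylic ether is cleaved much more slowly and C2 cannot epimerise without base.

**Compound list**

1 | 3,5-bis(benzyloxy)phenol | Oc1cc(OCc2ccccc2)cc(OCc2ccccc2)c1 | starting material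
2 | 3,5-bis(benzyloxy)-2-bromophenol | Oc1cc(OCc2ccccc2)cc(OCc2ccccc2)c1Br | intermediate
3 | [3,5-bis(benzyloxy)-2-bromophenoxy]trimethylsilane | C[Si](C)(C)Oc1cc(OCc2ccccc2)cc(OCc2ccccc2)c1Br | intermediate
4 | lithium 3,5-bis(benzyloxy)-2-(trimethylsilyl)phenolate | [Li+].[O-]c1cc(OCc2ccccc2)cc(OCc2ccccc2)c1[Si](C)(C)C | intermediate
5 | 3,5-bis(benzyloxy)-2-(trimethylsilyl)phenyl trifluoromethanesulfonate | C[Si](C)(C)c1c(OS(=O)(=O)C(F)(F)F)cc(OCc2ccccc2)cc1OCc1ccccc1 | intermediate
6 | 1-(2,3-dihydroxyphenyl)ethanone | CC(=O)c1cccc(O)c1O | starting material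
7 | 1-(5-bromo-2,3-dihydroxyphenyl)ethanone | CC(=O)c1cc(Br)cc(O)c1O | intermediate
8 | 6-bromo-8-hydroxy-2,2-dimethylchroman-4-one | CC1(C)CC(=O)c2cc(Br)cc(O)c2O1 | intermediate
9 | 8-(benzyloxy)-6-bromo-2,2-dimethylchroman-4-one | CC1(C)CC(=O)c2cc(Br)cc(OCc3ccccc3)c2O1 | intermediate
10 | 2-{[8-(benzyloxy)-2,2-dimethyl-4-oxochroman-6-yl]carbonyl}-3-methoxy-3-oxopropanoic acid (present as its salt before acidification) | COC(=O)C(C(=O)O)C(=O)c1cc(OCc2ccccc2)c2OC(C)(C)CC(=O)c2c1 | intermediate
11 | methyl 3-[8-(benzyloxy)-2,2-dimethyl-4-oxochroman-6-yl]-3-oxopropanoate | COC(=O)CC(=O)c1cc(OCc2ccccc2)c2OC(C)(C)CC(=O)c2c1 | intermediate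
12 | methyl (3S)-3-[8-(benzyloxy)-2,2-dimethyl-4-oxochroman-6-yl]-3-hydroxypropanoate | COC(=O)C[C@H](O)c1cc(OCc2ccccc2)c2OC(C)(C)CC(=O)c2c1 | intermediate
13 | methyl (3S)-3-[8-(benzyloxy)-2,2-dimethyl-4-oxochroman-6-yl]-3-[(trimethylsilyl)oxy]propanoate | COC(=O)C[C@H](O[Si](C)(C)C)c1cc(OCc2ccccc2)c2OC(C)(C)CC(=O)c2c1 | intermediate
14 | 3,5-bis(benzyloxy)benzyne | C1#CC(OCc2ccccc2)=CC(OCc2ccccc2)=C1 | intermediate
15 | potassium 2-{[(1S)-1-[8-(benzyloxy)-2,2-dimethyl-4-oxochroman-6-yl]-3-methoxy-3-oxopropyl]oxy}-4,6-bis(benzyloxy)benzen-1-ide | [K+].COC(=O)C[C@H](Oc1cc(OCc2ccccc2)cc(OCc2ccccc2)[c-]1)c1cc(OCc2ccccc2)c2OC(C)(C)CC(=O)c2c1 | intermediate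
16 | (2S)-5,7-bis(benzyloxy)-2-[8-(benzyloxy)-2,2-dimethyl-4-oxochroman-6-yl]chroman-4-one | CC1(C)CC(=O)c2cc([C@@H]3CC(=O)c4c(OCc5ccccc5)cc(OCc5ccccc5)cc4O3)cc(OCc3ccccc3)c2O1 | intermediate
17 | (2S)-5,7-dihydroxy-2-(8-hydroxy-2,2-dimethyl-4-oxochroman-6-yl)chroman-4-one | CC1(C)CC(=O)c2cc([C@@H]3CC(=O)c4c(O)cc(O)cc4O3)cc(O)c2O1 | target

**Step count and risks**

Total step count: 10. Longest linear sequence: 8 steps (6 to 17, steps 3 to 10); steps 1 and 2 make the aryne precursor and join at step 9.

Steps most likely to fail:

1. Step 9 (bears the label "Proposed new method:"). Proton transfer or enolisation of the ring D ketone may outrun O-arylation and acyl transfer, the alkoxide may undergo retro-aldol cleavage or β-elimination, and base-induced opening and reclosure of ring C may erode the configuration at C2. The fallback uses known chemistry, sets out from 11 and comes back at 16. Hydrogenation of 11 with the enantiomeric catalyst RuCl2[(S)-BINAP](dmf)n (H2, MeOH) would give methyl (3R)-3-[8-(benzyloxy)-2,2-dimethyl-4-oxochroman-6-yl]-3-hydroxypropanoate F1. A Mitsunobu reaction of F1 with phenol 1 (PPh3, DIAD, toluene, 0 °C) would give, with inversion at the carbinol carbon, methyl (3S)-3-[3,5-bis(benzyloxy)phenoxy]-3-[8-(benzyloxy)-2,2-dimethyl-4-oxochroman-6-yl]propanoate F2. Saponification (LiOH, THF/H2O) would give (3S)-3-[3,5-bis(benzyloxy)phenoxy]-3-[8-(benzyloxy)-2,2-dimethyl-4-oxochroman-6-yl]propanoic acid F3. Intramolecular Friedel–Crafts acylation of F3 (trifluoroacetic anhydride, CH2Cl2, 0 °C) at either of the two equivalent positions ortho to the ether oxygen would close ring C and give 16.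

2. Step 6. Incomplete CO insertion (direct coupling) or competing reaction at the enolisable ring D ketone may lower the efficiency of the carbonylative coupling. The fallback sets out from 9 and comes back at 11. Palladium-catalysed hydroxycarbonylation of 9 (Pd(OAc)2, Xantphos, CO, K2CO3, dioxane/H2O) would give 8-(benzyloxy)-2,2-dimethyl-4-oxochroman-6-carboxylic acid F4. Activation with 1,1'-carbonyldiimidazole (THF) would give [8-(benzyloxy)-2,2-dimethyl-4-oxochroman-6-yl](1H-imidazol-1-yl)methanone F5. Masamune–Brooks homologation of F5 with potassium methyl malonate, MgCl2 and Et3N, followed by acidic work-up, would give 11.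

3. Step 7. Facial discrimination on this bulky aryl β-keto ester may be insufficient, or conversion may be slow. The fallback sets out from 11 and comes back at 12: biocatalytic reduction with an (S)-selective ketoreductase chosen from a screening panel (NADPH recycled with glucose and glucose dehydrogenase, aqueous buffer/DMSO, 30 °C) would give 12 directly; this fallback makes no new compound (F0).

Further compounds
F1 | step 9 | methyl (3R)-3-[8-(benzyloxy)-2,2-dimethyl-4-oxochroman-6-yl]-3-hydroxypropanoate | COC(=O)C[C@@H](O)c1cc(OCc2ccccc2)c2OC(C)(C)CC(=O)c2c1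
F2 | step 9 | methyl (3S)-3-[3,5-bis(benzyloxy)phenoxy]-3-[8-(benzyloxy)-2,2-dimethyl-4-oxochroman-6-yl]propanoate | COC(=O)C[C@H](Oc1cc(OCc2ccccc2)cc(OCc2ccccc2)c1)c1cc(OCc2ccccc2)c2OC(C)(C)CC(=O)c2c1
F3 | step 9 | (3S)-3-[3,5-bis(benzyloxy)phenoxy]-3-[8-(benzyloxy)-2,2-dimethyl-4-oxochroman-6-yl]propanoic acid | OC(=O)C[C@H](Oc1cc(OCc2ccccc2)cc(OCc2ccccc2)c1)c1cc(OCc2ccccc2)c2OC(C)(C)CC(=O)c2c1
F4 | step 6 | 8-(benzyloxy)-2,2-dimethyl-4-oxochroman-6-carboxylic acid | OC(=O)c1cc(OCc2ccccc2)c2OC(C)(C)CC(=O)c2c1
F5 | step 6 | [8-(benzyloxy)-2,2-dimethyl-4-oxochroman-6-yl](1H-imidazol-1-yl)methanone | O=C(n1ccnc1)c1cc(OCc2ccccc2)c2OC(C)(C)CC(=O)c2c1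
F0 | step 7 | none | none
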